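**Plan**

1. Numbering (daucane): ring A = C1–C5, ring B = C1, C5–C10; C15 = methyl on C1; C4 carries OH and isopropyl, C6 the aroyloxy group, C8 the exocyclic C14, C9 the free OH; β = face of C15, α = face of H-5.
2. Retrosynthesis: the aryl ester and 9-OH (late allylic oxidation), the isopropyl group (C4 ketone), C15 (cuprate on the C1=C5 enone) and C14 (Wittig on a C8 ketone) are removed first; ring B is then cut at C9–C10 and C5–C6 in one formal (4+3) event.
3. Enabling feature: C6–C7–C8–C9, with oxygen on C6 and a carbonyl equivalent on C8, is a 1-silyloxy-3-siloxybuta-1,3-diene; C10–C1=C5 with the C4 carbonyl is the alkenylcarbenoid of a (3-oxocyclopent-1-enyl)diazoacetate, so ring A itself is the vinyl arm. The ester on C10 is a helper that later leaves as CO2.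
4. Forward: ring A is bought; ring B is made in step 4 (cyclopropanation forms C9–C10, Cope shift forms C5–C6); then C14, loss of the helper, C15, isopropyl, aryl ester and 9-OH follow.
5. Stereochemistry: C6 from the chiral dirhodium catalyst, relayed by the boat Cope shift; C1 by cuprate attack anti to the 6-silyloxy group; C5 by protonation (trans fusion); C4 by attack on the α face; C9 by oxygen delivery anti to C15.

Key step: step 4

Assumption: (E)-4-(tert-butyldimethylsilyloxy)but-3-en-2-one and 4-(tert-butyldimethylsilyloxy)benzoic acid are taken as catalogue compounds.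
Assumption: the S antipode of the dirhodium prolinate is assumed to give the cyclopropane configuration drawn; the R antipode would be used should the sense prove opposite.

Step 1
Reactants: 1 3-ethoxycyclopent-2-en-1-one; 2 methyl acetate
Product: 5 methyl 2-(3-oxocyclopent-1-en-1-yl)acetate, via lithium enolate 3 (not isolated), via carbinol adduct 4 (not isolated)
Conditions: LiN(iPr)2, THF, −78 °C (2 to 3); add 1, −78 → 0 °C; then 1 M HCl, rt
Reagents that add atoms: none
Why: Stork–Danheiser sequence, in which the ester enolate adds 1,2 to the vinylogous ester and acid work-up hydrolyses the enol ether with loss of water and ethanol to give the transposed enone; no lasting stereocentre is formed.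

Step 2
Reactants: 5 methyl 2-(3-oxocyclopent-1-en-1-yl)acetate
Product: 6 methyl 2-diazo-2-(3-oxocyclopent-1-en-1-yl)acetate
Conditions: p-ABSA, DBU, MeCN, 0 °C
Reagents that add atoms: 4-acetamidobenzenesulfonyl azide (p-ABSA), CC(=O)Nc1ccc(cc1)S(=O)(=O)N=[N+]=[N-]
Why: Regitz diazo transfer to the methylene that is doubly activated by the ester and the vinylogous ketone; the product is a cycloalkenyl diazoacetate whose vinyl terminus carries its substituent trans to the diazo carbon, a class that should not close to a pyrazole at ambient temperature.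

Step 3
Reactants: 7 (E)-4-(tert-butyldimethylsilyloxy)but-3-en-2-one
Product: 8 (E)-1-(tert-butyldimethylsilyloxy)-3-(trimethylsilyloxy)buta-1,3-diene
Conditions: TMSOTf, Et3N, Et2O, 0 °C
Reagents that add atoms: trimethylsilyl trifluoromethanesulfonate, C[Si](C)(C)OS(=O)(=O)C(F)(F)F
Why: soft enolisation of the methyl ketone (Danishefsky-type diene preparation), whose only α-hydrogens are on the methyl group, should give the 2-siloxy diene with the (E)-enol ether untouched.

Step 4
Reactants: 6 methyl 2-diazo-2-(3-oxocyclopent-1-en-1-yl)acetate; 8 (E)-1-(tert-butyldimethylsilyloxy)-3-(trimethylsilyloxy)buta-1,3-diene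
Product: 11 bicyclic keto ester (C4 and C8 ketones; C1=C10 double bond with CO2Me on C10; 6α-OTBS; H-5 β and cis to H-6), via divinylcyclopropane 9 (not isolated), via silyl enol ether 10 (not isolated)
Conditions: Rh2(S-DOSP)4 (1 mol %; DOSP = N-(4-dodecylphenylsulfonyl)prolinate), 8 (2.5 equiv), hexanes/PhCF3, −30 °C → rt, slow addition of 6; then 1 M HCl, THF, 0 °C
Reagents that add atoms: none
Why: The dirhodium prolinate should convert 6 into a rhodium alkenylcarbenoid whose carbene carbon (C10) cyclopropanates the terminal C8=C9 silyl enol ether bond of 8 with the cyclopentenyl group cis to the remaining (E)-silyloxyvinyl group; the cis-divinylcyclopropane 9 then undergoes a [3,3] shift that forms C5–C6 and breaks C8–C10, and acid work-up hydrolyses the trimethylsilyl enol ether 10 to the C8 ketone. The closest known reaction type is the tandem cyclopropanation/Cope rearrangement (formal (4+3) cycloaddition) of 1-cycloalkenyl diazoacetates with 2-siloxy dienes, which gives hydroazulenes. The three-membered ring closes by concerted, asynchronous [2+1] addition of the carbenoid, and the seven-membered ring closes by the sigmatropic shift through the boat transition state that the cis-cyclopropane enforces. The chiral carboxylate ligands set the absolute configuration of the cyclopropane, and the boat geometry, with the (E)-silyloxy group and the ring A carbon on C5 both pointing outward, transfers it to C6 and gives the cis C5/C6 relationship (C5 is erased and reset later). Site selectivity for the 1,1-disubstituted enol ether over the trans-1,2-disubstituted one should follow from the steric demand of donor/acceptor carbenoids. Attack at the carbene carbon, and not at the vinylogous position, is secured because the vinyl terminus is a ring carbon bearing the ketone.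

Step 5
Reactants: 11 bicyclic keto ester
Product: 12 methyl 6α-(tert-butyldimethylsilyloxy)-8-methylene-4-oxo ester of the C1=C5 enone (CO2Me on sp3 C10; mixture of C10 epimers, possibly with the C1=C10 tautomer)
Conditions: Ph3P=CH2 (from Ph3PCH3Br, KOtBu; 3 equiv), THF, −78 → 0 °C; aq. NH4Cl
Reagents that add atoms: methyltriphenylphosphonium bromide, C[P+](c1ccccc1)(c1ccccc1)c1ccccc1.[Br-]
Why: Wittig methylenation, in which the first equivalent of ylide converts the vinylogous β-keto ester into its extended enolate and so masks the ring A ketone and the ester, leaving only the C8 ketone to be olefinated; C6 is untouched and the labile C5/C10 centre is removed in step 6.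

Step 6
Reactants: 12 methylene keto ester
Product: 13 6α-(tert-butyldimethylsilyloxy)-8-methylene-bicyclo[5.3.0]dec-1(5)-en-4-one (daucane numbering; ring-fusion enone)
Conditions: LiCl, H2O, DMSO, 130 °C
Reagents that add atoms: none
Why: Krapcho dealkoxycarbonylation of a vinylogous β-keto ester (the Hagemann-ester type), in which chloride demethylates the ester and the carboxylate loses CO2 to a dienolate that water protonates to the conjugated tetrasubstituted enone.

Step 7
Reactants: 13 ring-fusion enone
Product: 15 trans-fused ketone (15β-methyl on C1; H-5 α; 6α-OTBS; 8-methylene; C4 ketone), via silyl enol ether 14 (not isolated)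
Conditions: Me2CuLi (from MeLi, CuI), TMSCl, Et2O/THF, −78 → −30 °C; then 1 M HCl, THF, 0 °C
Reagents that add atoms: lithium dimethylcuprate, [Li+].C[Cu-]C
Why: silyl-chloride-accelerated cuprate 1,4-addition with in situ trapping of the enolate (so no β-silyloxy enolate can eliminate), in which methyl should add anti to the pseudoaxial 6-silyloxy group held by allylic strain against the carbonyl, and protonation of 14 opposite the new angular methyl should give the trans ring fusion.

Step 8
Reactants: 15 trans-fused ketone
Product: 16 tertiary alcohol (4β-OH, 4α-isopropyl; 6α-OTBS; 8-methylene)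
Conditions: iPrMgCl, CeCl3 (anhydrous), THF, −78 → 0 °C
Reagents that add atoms: isopropylmagnesium chloride, CC(C)[Mg]Cl
Why: cerium-mediated Grignard addition (weakly basic, so the enolisable β-silyloxy ketone should neither enolise nor eliminate), with the nucleophile entering on the α face, away from the angular methyl and the C6 branch, to give the 4β-alcohol.

Step 9
Reactants: 16 tertiary alcohol
Product: 17 diol (4β-OH, 6α-OH; 8-methylene)
Conditions: TBAF, THF, rt
Reagents that add atoms: none
Why: fluoride cleavage of the secondary silyl ether; no other group in 16 is fluoride-sensitive and no stereocentre is touched.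

Step 10
Reactants: 17 diol; 18 4-(tert-butyldimethylsilyloxy)benzoic acid
Product: 19 6α-[4-(tert-butyldimethylsilyloxy)benzoyloxy] ester (4β-OH free; 8-methylene)
Conditions: DCC, DMAP, CH2Cl2, rt
Reagents that add atoms: none
Why: Steglich esterification, in which the secondary C6 hydroxyl should react and the tertiary C4 hydroxyl should not; C6 keeps its configuration because its C–O bond is not broken.

Step 11
Reactants: 19 silyl-protected ester
Product: 20 9α-hydroxy ester (phenol still silylated)
Conditions: SeO2 (cat.), t-BuOOH, CH2Cl2, 0 °C → rt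
Reagents that add atoms: selenium dioxide (oxygen carrier), O=[Se]=O; tert-butyl hydroperoxide (terminal oxygen source), CC(C)(C)OO
Why: selenium dioxide allylic hydroxylation (ene reaction, then [2,3]-sigmatropic shift that returns the double bond to the exocyclic position), in which C9 should be preferred over C7 (deactivated by the neighbouring acyloxy-bearing carbon) and oxygen should arrive on the α face because the angular methyl shields the β face of C9.

Step 12
Reactants: 20 9α-hydroxy ester
Product: 21 ferugin
Conditions: HF·pyridine, pyridine, THF, 0 °C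
Reagents that add atoms: none
Why: selective cleavage of the aryl silyl ether with buffered hydrogen fluoride; the benzoate, the allylic alcohol and the exocyclic alkene should be inert.

**Compound list**

1 | 3-ethoxycyclopent-2-en-1-one | CCOC1=CC(=O)CC1 | starting material
2 | methyl acetate | CC(=O)OC | starting material
3 | lithium enolate of methyl acetate (not isolated) | [Li+].[O-]C(=C)OC | intermediate
4 | methyl 2-(3-ethoxy-1-hydroxycyclopent-2-en-1-yl)acetate (racemic, not isolated) | CCOC1=CC(O)(CC(=O)OC)CC1 | intermediate
5 | methyl 2-(3-oxocyclopent-1-en-1-yl)acetate | COC(=O)CC1=CC(=O)CC1 | intermediate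
6 | methyl 2-diazo-2-(3-oxocyclopent-1-en-1-yl)acetate | COC(=O)C(=[N+]=[N-])C1=CC(=O)CC1 | intermediate
7 | (E)-4-(tert-butyldimethylsilyloxy)but-3-en-2-one | CC(=O)/C=C/O[Si](C)(C)C(C)(C)C | starting material
8 | (E)-1-(tert-butyldimethylsilyloxy)-3-(trimethylsilyloxy)buta-1,3-diene | C=C(O[Si](C)(C)C)/C=C/O[Si](C)(C)C(C)(C)C | intermediate
9 | cis-divinylcyclopropane: methyl 1-(3-oxocyclopent-1-enyl)-2-[(E)-2-(tert-butyldimethylsilyloxy)vinyl]-2-(trimethylsilyloxy)cyclopropanecarboxylate, cyclopentenyl cis to silyloxyvinyl (not isolated) | COC(=O)[C@]1(C2=CC(=O)CC2)C[C@@]1(O[Si](C)(C)C)/C=C/O[Si](C)(C)C(C)(C)C | intermediate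
10 | bicyclic trimethylsilyl enol ether (C7=C8 enol ether, C1=C10 ester alkene, 6α-OTBS, H-5 cis to H-6; not isolated) | C[Si](C)(C)OC1=C[C@H](O[Si](C)(C)C(C)(C)C)[C@H]2C(CCC2=O)=C(C(=O)OC)C1 | intermediate
11 | bicyclic keto ester (C4 and C8 ketones, C1=C10 alkene with 10-CO2Me, 6α-OTBS, H-5 β) | O=C1C[C@H](O[Si](C)(C)C(C)(C)C)[C@H]2C(CCC2=O)=C(C(=O)OC)C1 | intermediate
12 | methylene keto ester (C1=C5 enone, 8-methylene, 6α-OTBS, 10-CO2Me, C10 epimers) | C=C1C[C@H](O[Si](C)(C)C(C)(C)C)C2=C(CCC2=O)C(C(=O)OC)C1 | intermediate
13 | ring-fusion enone (C1=C5 enone, C4 ketone, 8-methylene, 6α-OTBS) | C=C1C[C@H](O[Si](C)(C)C(C)(C)C)C2=C(CCC2=O)CC1 | intermediate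
14 | C4=C5 trimethylsilyl enol ether with 15β-methyl on C1 (not isolated) | C=C1C[C@H](O[Si](C)(C)C(C)(C)C)C2=C(O[Si](C)(C)C)CC[C@]2(C)CC1 | intermediate
15 | trans-fused ketone (15β-Me, H-5 α, 6α-OTBS, 8-methylene, C4 ketone) | C=C1C[C@H](O[Si](C)(C)C(C)(C)C)[C@@H]2[C@](C)(CCC2=O)CC1 | intermediate
16 | tertiary alcohol (4β-OH, 4α-isopropyl, 6α-OTBS, 8-methylene) | C=C1C[C@H](O[Si](C)(C)C(C)(C)C)[C@@H]2[C@](C)(CC[C@@]2(O)C(C)C)CC1 | intermediate
17 | diol (4β-OH, 6α-OH, 8-methylene) | C=C1C[C@H](O)[C@@H]2[C@](C)(CC[C@@]2(O)C(C)C)CC1 | intermediate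
18 | 4-(tert-butyldimethylsilyloxy)benzoic acid | CC(C)(C)[Si](C)(C)Oc1ccc(cc1)C(=O)O | starting material
19 | 6α-[4-(tert-butyldimethylsilyloxy)benzoyloxy] ester of 17 | C=C1C[C@H](OC(=O)c2ccc(O[Si](C)(C)C(C)(C)C)cc2)[C@@H]2[C@](C)(CC[C@@]2(O)C(C)C)CC1 | intermediate
20 | 9α-hydroxy derivative of 19 (O-silyl ferugin) | C=C1C[C@H](OC(=O)c2ccc(O[Si](C)(C)C(C)(C)C)cc2)[C@@H]2[C@](C)(CC[C@@]2(O)C(C)C)C[C@@H]1O | intermediate
21 | ferugin | C=C1C[C@H](OC(=O)c2ccc(O)cc2)[C@@H]2[C@](C)(CC[C@@]2(O)C(C)C)C[C@@H]1O | target

**Step count and weak points**

Total steps: 12. Longest linear sequence: 11 steps (steps 1, 2 and 4–12, from 3-ethoxycyclopent-2-en-1-one); step 3 is a one-step side branch.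

Step 4. The ketone-conjugated cyclopentenyl group is a weak donor, so asymmetric induction by the catalyst may be low, and the polarised siloxydiene may capture the carbenoid stepwise and collapse to a five-membered ring. The fallback replaces catalyst control by auxiliary control, which is established for alkenylcarbenoid cyclopropanation in hydrocarbon solvent. It sets out from 5: saponification (LiOH, THF/H2O) should give 2-(3-oxocyclopent-1-en-1-yl)acetic acid F1, and coupling with (S)-pantolactone (DCC, DMAP) the pantolactonyl ester F2. Diazo transfer (p-ABSA, DBU) should then give the pantolactonyl diazoacetate F3. Its decomposition with achiral Rh2(O2CC7H15)4 in pentane in the presence of 8 should give the pantolactonyl cis-divinylcyclopropane F4, which rearranges to the pantolactonyl silyl enol ether F5 and is hydrolysed by dilute acid to the pantolactonyl keto ester F6. Wittig methylenation as in step 5 should give the pantolactonyl methylene ester F7. Cleavage of the auxiliary ester (LiOH, H2O2, THF/H2O, 0 °C) and warming of the free vinylogous β-keto acid (toluene, 70 °C) should return the route at 13.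

Step 7. 1,4-Addition to the tetrasubstituted enone may be slow and lose out to γ-deprotonation, or methyl may be delivered to the wrong face. The fallback builds the angular methyl by hydroxyl-directed cyclopropanation and reductive ring opening, starting from 13. Oxazaborolidine-catalysed (CBS) borane reduction under reagent control should give the 4β-allylic alcohol F8. Simmons–Smith cyclopropanation (Et2Zn, CH2I2), directed by that hydroxyl to the β face of the C1=C5 bond, should give the cyclopropyl carbinol F9. Dess–Martin oxidation should give the cyclopropyl ketone F10. Li in NH3/THF should cleave the exocyclic cyclopropane bond at C5, the one that overlaps with the carbonyl, leaving the methyl on C1 and returning the route at 15.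

Step 11. Oxygen transfer may show poor facial selectivity, or the alcohol may be over-oxidised to the enone. The fallback sets out from 19 and takes the oxidation deliberately to the ketone stage: excess SeO2/t-BuOOH followed by Dess–Martin periodinane on the crude alcohol mixture should give the α-methylene ketone F11. Oxazaborolidine-catalysed (CBS) reduction with catecholborane, with the catalyst antipode chosen for the 9α-alcohol, should return the route at 20.

**Further compounds**

F1 | step 4 | 2-(3-oxocyclopent-1-en-1-yl)acetic acid | OC(=O)CC1=CC(=O)CC1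
F2 | step 4 | (S)-pantolactonyl 2-(3-oxocyclopent-1-en-1-yl)acetate | CC1(C)COC(=O)[C@H]1OC(=O)CC1=CC(=O)CC1
F3 | step 4 | (S)-pantolactonyl 2-diazo-2-(3-oxocyclopent-1-en-1-yl)acetate | CC1(C)COC(=O)[C@H]1OC(=O)C(=[N+]=[N-])C1=CC(=O)CC1
F4 | step 4 | pantolactonyl cis-divinylcyclopropane | CC1(C)COC(=O)[C@H]1OC(=O)[C@]1(C2=CC(=O)CC2)C[C@@]1(O[Si](C)(C)C)/C=C/O[Si](C)(C)C(C)(C)C
F5 | step 4 | pantolactonyl silyl enol ether | C[Si](C)(C)OC1=C[C@H](O[Si](C)(C)C(C)(C)C)[C@H]2C(CCC2=O)=C(C(=O)O[C@@H]3C(=O)OCC3(C)C)C1
F6 | step 4 | pantolactonyl keto ester | O=C1C[C@H](O[Si](C)(C)C(C)(C)C)[C@H]2C(CCC2=O)=C(C(=O)O[C@@H]3C(=O)OCC3(C)C)C1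
F7 | step 4 | pantolactonyl methylene ester | C=C1C[C@H](O[Si](C)(C)C(C)(C)C)C2=C(CCC2=O)C(C(=O)O[C@@H]3C(=O)OCC3(C)C)C1
F8 | step 7 | 4β-allylic alcohol | C=C1C[C@H](O[Si](C)(C)C(C)(C)C)C2=C(CC[C@@H]2O)CC1
F9 | step 7 | cyclopropyl carbinol (β-cyclopropane across C1–C5) | C=C1C[C@H](O[Si](C)(C)C(C)(C)C)[C@@]23C[C@@]2(CC[C@@H]3O)CC1
F10 | step 7 | cyclopropyl ketone | C=C1C[C@H](O[Si](C)(C)C(C)(C)C)[C@@]23C[C@@]2(CCC3=O)CC1
F11 | step 11 | α-methylene ketone (9-oxo derivative of 19) | C=C1C[C@H](OC(=O)c2ccc(O[Si](C)(C)C(C)(C)C)cc2)[C@@H]2[C@](C)(CC[C@@]2(O)C(C)C)CC1=O
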